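Ring numbering: O1, C2 (aryl), C4 (carbinol), C6 (arylethyl). The disconnection is the exocyclic bond from C6 of the tetrahydropyran to the first CH2 of the chain. It exploits that C6 is bonded to O1 and stands 1,3 to the C4 oxygen, so O1–C6–C5–C4–O is a latent vinylogous carboxylate. The precursor is therefore a kavalactone-like (S)-6-aryl-4-methoxy-5,6-dihydro-2-pyranone from one asymmetric hetero-Diels–Alder step. A 2-arylethyl Grignard reagent adds to its lactone carbonyl and acid triggers a Stork–Danheiser-type transposition. One operation joins both halves and recasts the lactone as the 2,6-disubstituted dihydropyran-4-one. The lone stereocentre then steers two hydride deliveries that set C6 and C4.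

Key step: step 6

Assumption: (S)-BINOL–Ti(IV) is taken to direct the diene to the Si face of the benzyl-protected aromatic aldehyde, the sense it shows in related carbonyl additions. Should the opposite sense be found, (R)-BINOL is used and nothing else changes.

Step 1
Reactants: 1 3,4-dihydroxy-5-methoxybenzaldehyde (5-hydroxyvanillin)
Product: 2 3,4-bis(benzyloxy)-5-methoxybenzaldehyde
Conditions: BnBr (2.3 equiv), K2CO3, DMF, 60 °C
Reagents that add atoms: benzyl bromide, BrCc1ccccc1
Why: Williamson ether synthesis in which both phenoxides are alkylated while the aldehyde is inert, with no stereocentre involved.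

Step 2
Reactants: 3 methyl (E)-3-methoxybut-2-enoate
Product: 4 1,3-dimethoxy-1-(trimethylsilyloxy)buta-1,3-diene (Brassard's diene)
Conditions: LDA (1.1 equiv), THF, −78 °C; then TMSCl, −78 °C to rt; distillation
Reagents that add atoms: chlorotrimethylsilane, C[Si](C)(C)Cl
Why: Kinetic γ-deprotonation of the β-methoxy enoate gives the extended dienolate, which TMSCl traps on oxygen (standard silyl ketene acetal formation).

Step 3
Reactants: 2 3,4-bis(benzyloxy)-5-methoxybenzaldehyde; 4 Brassard's diene
Product: 6 (6S)-6-[3,4-bis(benzyloxy)-5-methoxyphenyl]-4-methoxy-5,6-dihydro-2H-pyran-2-one, via silyl orthoester cycloadduct 5 (not isolated)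
Conditions: (S)-BINOL (20 mol %), Ti(OiPr)4 (10 mol %), 4 Å MS, toluene, 0 °C; then TFA (cat.), CH2Cl2, 0 °C
Reagents that add atoms: none
Why: Catalytic asymmetric hetero-Diels–Alder reaction (or its stepwise Mukaiyama aldol–lactonisation equivalent), in which the aldehyde bound to the (S)-BINOLate–Ti(IV) centre exposes its Si face to the CH2 terminus of the diene and so sets the (S) benzylic stereocentre, after which acid-induced collapse of the orthoester releases the lactone.

Step 4
Reactants: 7 2-(3,4-dihydroxyphenyl)ethanol (hydroxytyrosol)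
Product: 8 2-[3,4-bis(benzyloxy)phenyl]ethanol
Conditions: BnBr (2.1 equiv), K2CO3, acetone, reflux
Reagents that add atoms: benzyl bromide, BrCc1ccccc1
Why: Williamson ether synthesis that is selective for the two phenols, because carbonate ionises only these and leaves the primary alcohol free.

Step 5
Reactants: 8 2-[3,4-bis(benzyloxy)phenyl]ethanol
Product: 9 4-(2-bromoethyl)-1,2-bis(benzyloxy)benzene
Conditions: CBr4, PPh3, CH2Cl2, 0 °C
Reagents that add atoms: tetrabromomethane, BrC(Br)(Br)Br
Why: Appel reaction, an SN2 displacement of the alkoxyphosphonium ion at an unhindered primary carbon under neutral conditions that leave benzyl ethers intact.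

Step 6
Reactants: 6 (6S)-6-[3,4-bis(benzyloxy)-5-methoxyphenyl]-4-methoxy-5,6-dihydro-2H-pyran-2-one; 9 4-(2-bromoethyl)-1,2-bis(benzyloxy)benzene
Product: 12 (2S)-2-[3,4-bis(benzyloxy)-5-methoxyphenyl]-6-{2-[3,4-bis(benzyloxy)phenyl]ethyl}-2,3-dihydro-4H-pyran-4-one, via Grignard reagent 10 (not isolated), via lactol 11 (not isolated)
Conditions: 9, Mg, THF, rt; 6, LaCl3·2LiCl (1 equiv), THF, −78 °C, then 10 (1.1 equiv), to −40 °C; then 1 M HCl, THF, 0 °C to rt (short contact)
Reagents that add atoms: water, O (supplies the C4 carbonyl oxygen)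
Why: The lanthanide-activated lactone carbonyl of 6 takes up the primary Grignard reagent 10 by 1,2-addition to give the six-membered lactolate of 11; aqueous acid then ionises the C–OH to an oxocarbenium ion delocalised over O1–C=C–C(OMe), water adds at the methoxy-bearing terminus and methanol leaves, so the former ester carbon becomes C6 of an enone and the former enol-ether carbon becomes the C4 ketone. The closest known reaction types are the Stork–Danheiser alkylative carbonyl transposition of vinylogous esters and the lactol-forming addition of organometallics to δ-lactones used for C-glycosides. No new ring is made: the pyran ring of 6 is carried through, and should 11 open to its δ-hydroxy-β-methoxyenone tautomer it should re-close by 6-exo-trig attack of the benzylic hydroxyl on the ketone, the only ring size within reach. No lasting stereocentre is created, since the lactol carbon ends sp2, and the benzylic C2–O bond is never broken, so the (S) centre from step 3 is retained and later controls C6 and C4. The step needs 1,2- over 1,4-addition (hard Mg/La reagent, no copper), single over double addition (the cyclic lanthanide lactolate should persist at low temperature and only a slight excess of 10 is used) and addition over γ-deprotonation (LaCl3·2LiCl raises carbonyl electrophilicity and tempers basicity).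

Step 7
Reactants: 12 (2S)-2-[3,4-bis(benzyloxy)-5-methoxyphenyl]-6-{2-[3,4-bis(benzyloxy)phenyl]ethyl}-2,3-dihydro-4H-pyran-4-one
Product: 14 (2S,6S)-2-[3,4-bis(benzyloxy)-5-methoxyphenyl]-6-{2-[3,4-bis(benzyloxy)phenyl]ethyl}tetrahydro-4H-pyran-4-one (2,6-cis), via silyl enol ether 13 (not isolated)
Conditions: Cu(OAc)2·H2O (5 mol %), 1,2-bis(diphenylphosphino)benzene (5 mol %), PhMe2SiH (2 equiv), toluene, rt; then 1 M HCl, THF, 0 °C
Reagents that add atoms: none
Why: Copper hydride-catalysed conjugate reduction (Stryker-type 1,4-hydrosilylation, known also for chromones), in which hydride should reach C6 along the axial trajectory on the face anti to the pseudo-equatorial C2 aryl group, the sense in which cuprates give 2,6-trans adducts, so the chain ends equatorial and 2,6-cis, which is also the thermodynamically preferred isomer, while benzyl ethers are untouched.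

Step 8
Reactants: 14 (2S,6S)-2-[3,4-bis(benzyloxy)-5-methoxyphenyl]-6-{2-[3,4-bis(benzyloxy)phenyl]ethyl}tetrahydro-4H-pyran-4-one
Product: 15 (2S,4S,6S)-2-[3,4-bis(benzyloxy)-5-methoxyphenyl]-6-{2-[3,4-bis(benzyloxy)phenyl]ethyl}tetrahydro-2H-pyran-4-ol (4-OH axial, trans to both substituents)
Conditions: L-Selectride (1.3 equiv), THF, −78 °C; then aq NaOH, H2O2, 0 °C
Reagents that add atoms: none
Why: Sterically controlled ketone reduction, in which the bulky tri-sec-butylborohydride should attack the chair with both C2 and C6 substituents equatorial from the equatorial side and so give the axial (4S) alcohol.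

Step 9
Reactants: 15 (2S,4S,6S)-2-[3,4-bis(benzyloxy)-5-methoxyphenyl]-6-{2-[3,4-bis(benzyloxy)phenyl]ethyl}tetrahydro-2H-pyran-4-ol
Product: 16 (2S,4S,6S)-2-(3,4-dihydroxy-5-methoxyphenyl)-6-[2-(3,4-dihydroxyphenyl)ethyl]tetrahydro-2H-pyran-4-ol (target)
Conditions: H2 (1 atm), 10% Pd/C, EtOAc–MeOH, rt, stopped after uptake of 4 equiv
Reagents that add atoms: none
Why: Catalytic hydrogenolysis cleaves the four aryl benzyl ethers under neutral conditions far faster than the secondary ring benzylic C2–O bond, and no stereocentre is touched.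

Compound list
1 | 3,4-dihydroxy-5-methoxybenzaldehyde (5-hydroxyvanillin) | COc1cc(C=O)cc(O)c1O | starting material
2 | 3,4-bis(benzyloxy)-5-methoxybenzaldehyde | COc1cc(C=O)cc(OCc2ccccc2)c1OCc1ccccc1 | intermediate
3 | methyl (E)-3-methoxybut-2-enoate | CO/C(C)=C/C(=O)OC | starting material
4 | 1,3-dimethoxy-1-(trimethylsilyloxy)buta-1,3-diene (ketene acetal geometry not defined, lost in step 3) | C=C(OC)C=C(OC)O[Si](C)(C)C | intermediate
5 | (6S)-6-[3,4-bis(benzyloxy)-5-methoxyphenyl]-2,4-dimethoxy-2-(trimethylsilyloxy)-5,6-dihydro-2H-pyran (orthoester carbon undefined) | COc1cc([C@@H]2CC(OC)=CC(OC)(O[Si](C)(C)C)O2)cc(OCc2ccccc2)c1OCc1ccccc1 | intermediate (not isolated)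
6 | (6S)-6-[3,4-bis(benzyloxy)-5-methoxyphenyl]-4-methoxy-5,6-dihydro-2H-pyran-2-one | COc1cc([C@@H]2CC(OC)=CC(=O)O2)cc(OCc2ccccc2)c1OCc1ccccc1 | intermediate
7 | 2-(3,4-dihydroxyphenyl)ethanol (hydroxytyrosol) | OCCc1ccc(O)c(O)c1 | starting material
8 | 2-[3,4-bis(benzyloxy)phenyl]ethanol | OCCc1ccc(OCc2ccccc2)c(OCc2ccccc2)c1 | intermediate
9 | 4-(2-bromoethyl)-1,2-bis(benzyloxy)benzene | BrCCc1ccc(OCc2ccccc2)c(OCc2ccccc2)c1 | intermediate
10 | 2-[3,4-bis(benzyloxy)phenyl]ethylmagnesium bromide | Br[Mg]CCc1ccc(OCc2ccccc2)c(OCc2ccccc2)c1 | intermediate (not isolated)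
11 | (6S)-6-[3,4-bis(benzyloxy)-5-methoxyphenyl]-2-{2-[3,4-bis(benzyloxy)phenyl]ethyl}-4-methoxy-5,6-dihydro-2H-pyran-2-ol (lactol carbon undefined; formed on acidification of its metal alkoxide) | COc1cc([C@@H]2CC(OC)=CC(O)(CCc3ccc(OCc4ccccc4)c(OCc4ccccc4)c3)O2)cc(OCc2ccccc2)c1OCc1ccccc1 | intermediate (not isolated)
12 | (2S)-2-[3,4-bis(benzyloxy)-5-methoxyphenyl]-6-{2-[3,4-bis(benzyloxy)phenyl]ethyl}-2,3-dihydro-4H-pyran-4-one | COc1cc([C@@H]2CC(=O)C=C(CCc3ccc(OCc4ccccc4)c(OCc4ccccc4)c3)O2)cc(OCc2ccccc2)c1OCc1ccccc1 | intermediate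
13 | (2S,6S)-2-[3,4-bis(benzyloxy)-5-methoxyphenyl]-6-{2-[3,4-bis(benzyloxy)phenyl]ethyl}-4-[dimethyl(phenyl)silyloxy]-3,6-dihydro-2H-pyran | COc1cc([C@@H]2CC(O[Si](C)(C)c3ccccc3)=C[C@H](CCc3ccc(OCc4ccccc4)c(OCc4ccccc4)c3)O2)cc(OCc2ccccc2)c1OCc1ccccc1 | intermediate (not isolated)
14 | (2S,6S)-2-[3,4-bis(benzyloxy)-5-methoxyphenyl]-6-{2-[3,4-bis(benzyloxy)phenyl]ethyl}tetrahydro-4H-pyran-4-one | COc1cc([C@@H]2CC(=O)C[C@H](CCc3ccc(OCc4ccccc4)c(OCc4ccccc4)c3)O2)cc(OCc2ccccc2)c1OCc1ccccc1 | intermediate
15 | (2S,4S,6S)-2-[3,4-bis(benzyloxy)-5-methoxyphenyl]-6-{2-[3,4-bis(benzyloxy)phenyl]ethyl}tetrahydro-2H-pyran-4-ol | COc1cc([C@@H]2C[C@@H](O)C[C@H](CCc3ccc(OCc4ccccc4)c(OCc4ccccc4)c3)O2)cc(OCc2ccccc2)c1OCc1ccccc1 | intermediate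
16 | (2S,4S,6S)-2-(3,4-dihydroxy-5-methoxyphenyl)-6-[2-(3,4-dihydroxyphenyl)ethyl]tetrahydro-2H-pyran-4-ol | COc1cc([C@@H]2C[C@@H](O)C[C@H](CCc3ccc(O)c(O)c3)O2)cc(O)c1O | target

Total step count: 9. Longest linear sequence: 6 steps (steps 1, 3, 6, 7, 8, 9; the branches through steps 2 and 4–5 are equally long).

Steps most likely to fail

Step 6. The basic Grignard reagent may deprotonate C5 of the lactone and start an E1cB opening of the benzylic C–O bond. The lactolate may also collapse early and take up a second equivalent of nucleophile. The fallback makes the same bond with a soft nucleophile at the enone oxidation level. It sets out from 2 (with 10 prepared as before).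
- (S)-BINOL/Ti(OiPr)4-catalysed hetero-Diels–Alder reaction of 2 with Danishefsky's diene, followed by TFA work-up, should give (2S)-2-[3,4-bis(benzyloxy)-5-methoxyphenyl]-2,3-dihydro-4H-pyran-4-one F1.
- Copper-catalysed conjugate addition of 10 (CuBr·SMe2, TMSCl, THF, −78 °C) should proceed by axial attack. It should give the 2,6-trans trimethylsilyl enol ether F2.
- Saegusa–Ito oxidation (Pd(OAc)2, MeCN) erases the wrongly configured C6 centre and comes back to the route at 12.

Step 7. The electron-rich, β,β-disubstituted vinylogous ester may accept Cu–H too slowly. Carbonyl 1,2-reduction may compete, or facial selectivity may be poor. The fallback changes the protecting-group plan so that heterogeneous hydrogenation can set C6. It sets out from 12.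
- H2 over Pd/C in EtOAc–MeOH should add hydrogen to the ring alkene from the face opposite the aryl group and cleave all benzyl ethers. This should give the 2,6-cis tetraphenol ketone F3.
- TBSCl and imidazole in DMF should give the tetrakis(TBS) ketone F4.
- L-Selectride at −78 °C with a buffered work-up should give the axial tetrakis(TBS) alcohol F5.
- Et3N·3HF in THF removes the silyl groups and comes back to the route at 16.

Step 3. Slow cycloaddition of the electron-rich aldehyde may let an uncatalysed or silyl-cation-catalysed background reaction erode the enantioselectivity. The fallback activates the nucleophile instead of the aldehyde. It sets out from 2.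
- A copper fluoride–Tol-BINAP-catalysed vinylogous aldol addition uses the trimethylsilyl dienolate of 2,2,6-trimethyl-1,3-dioxin-4-one, with the ligand antipode chosen for the (S)-carbinol. After acidic work-up it should give the hydroxy dioxinone F6.
- Thermolysis in refluxing toluene generates the acylketene, which the δ-hydroxyl traps to give the β-keto-δ-lactone F7.
- O-methylation (Me2SO4, K2CO3, acetone) comes back to the route at 6.

Further compounds
F1 | step 6 | (2S)-2-[3,4-bis(benzyloxy)-5-methoxyphenyl]-2,3-dihydro-4H-pyran-4-one | COc1cc([C@@H]2CC(=O)C=CO2)cc(OCc2ccccc2)c1OCc1ccccc1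
F2 | step 6 | (2S,6R)-2-[3,4-bis(benzyloxy)-5-methoxyphenyl]-6-{2-[3,4-bis(benzyloxy)phenyl]ethyl}-4-(trimethylsilyloxy)-3,6-dihydro-2H-pyran (2,6-trans) | COc1cc([C@@H]2CC(O[Si](C)(C)C)=C[C@@H](CCc3ccc(OCc4ccccc4)c(OCc4ccccc4)c3)O2)cc(OCc2ccccc2)c1OCc1ccccc1
F3 | step 7 | (2S,6S)-2-(3,4-dihydroxy-5-methoxyphenyl)-6-[2-(3,4-dihydroxyphenyl)ethyl]tetrahydro-4H-pyran-4-one | COc1cc([C@@H]2CC(=O)C[C@H](CCc3ccc(O)c(O)c3)O2)cc(O)c1O
F4 | step 7 | (2S,6S)-2-[3,4-bis(tert-butyldimethylsilyloxy)-5-methoxyphenyl]-6-{2-[3,4-bis(tert-butyldimethylsilyloxy)phenyl]ethyl}tetrahydro-4H-pyran-4-one | COc1cc([C@@H]2CC(=O)C[C@H](CCc3ccc(O[Si](C)(C)C(C)(C)C)c(O[Si](C)(C)C(C)(C)C)c3)O2)cc(O[Si](C)(C)C(C)(C)C)c1O[Si](C)(C)C(C)(C)C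
F5 | step 7 | (2S,4S,6S)-2-[3,4-bis(tert-butyldimethylsilyloxy)-5-methoxyphenyl]-6-{2-[3,4-bis(tert-butyldimethylsilyloxy)phenyl]ethyl}tetrahydro-2H-pyran-4-ol | COc1cc([C@@H]2C[C@@H](O)C[C@H](CCc3ccc(O[Si](C)(C)C(C)(C)C)c(O[Si](C)(C)C(C)(C)C)c3)O2)cc(O[Si](C)(C)C(C)(C)C)c1O[Si](C)(C)C(C)(C)C
F6 | step 3 | 6-{(2S)-2-[3,4-bis(benzyloxy)-5-methoxyphenyl]-2-hydroxyethyl}-2,2-dimethyl-4H-1,3-dioxin-4-one | COc1cc([C@@H](O)CC2=CC(=O)OC(C)(C)O2)cc(OCc2ccccc2)c1OCc1ccccc1
F7 | step 3 | (6S)-6-[3,4-bis(benzyloxy)-5-methoxyphenyl]dihydro-2H-pyran-2,4(3H)-dione | COc1cc([C@@H]2CC(=O)CC(=O)O2)cc(OCc2ccccc2)c1OCc1ccccc1
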